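**Retrosynthetic overview**

1. The target is a (3S)-5,7-dimethoxyphthalide joined through (CH2)6 to C2 of a (2S,5S,7S)-7-methyl-1,6-dioxaspiro[4.4]nonane (ring A: O1–C2–C3–C4–C5; ring B: C5–O6–C7–C8–C9).
2. Enabling feature: spiro C5 is a ketone carbon flanked by C4H2, so O1–C5–C4 of ring A is the O=C–CH3 unit of an α-acetyl-γ-lactone dianion. Ring B (O6, C7 with its methyl, C8, C9) is the (5S)-γ-valerolactone ring of that same reagent; its carbonyl is a traceless activating group, lost later as CO2.
3. Key disconnection: C3–C4 and O1–C2 in one pot. The dianion is C-alkylated by (R)-glycidyl triflate, then the enolate oxygen opens the strained epoxide 5-exo with inversion; this sets C2 and closes ring A.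
4. Chain: the CH2OH left on C2 becomes pent-4-enyl (Cu-catalysed Grignard coupling). Cross-metathesis with (S)-3-allyl-5,7-dimethoxyphthalide (Brown allylboration, then lithiation/CO2) and hydrogenation give the C6 tether.
5. Ring order: γ-lactone (latent ring B) → ring A (key step) → phthalide (separate fragment) → ring B and spiro C5 last, by saponification, decarboxylation and spiroketalization.

Key step: step 3

Remark: C5 of a 2,7-dialkyl-1,6-dioxaspiro[4.4]nonane is taken to have no marked thermodynamic preference; it is therefore formed last under equilibrating acid, and the unwanted spiro epimer is separated, re-equilibrated and recycled.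

**Route**

Step 1
Reactants: 1 ethyl acetoacetate; 2 (S)-propylene oxide
Product: 3 (5S)-3-acetyl-5-methyloxolan-2-one
Conditions: NaOEt (1 equiv), EtOH, 0 °C → rt; AcOH
Reagents that add atoms: none
Why: Alkylation of the acetoacetate anion by the epoxide at its unsubstituted carbon and lactonisation of the resulting alkoxide with loss of ethanol (acetoacetic ester synthesis of an α-acyl-γ-lactone); the oxirane stereocentre is not touched and becomes C5 of the lactone (later C7 of the spiroketal), while C3 is an inconsequential, enolisable centre.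

Step 2
Reactants: 4 (S)-glycidol
Product: 5 [(2R)-oxiran-2-yl]methyl trifluoromethanesulfonate
Conditions: Tf2O, 2,6-lutidine, CH2Cl2, −78 → −40 °C; cold aqueous work-up, used at once
Reagents that add atoms: trifluoromethanesulfonic anhydride, O=S(=O)(OS(=O)(=O)C(F)(F)F)C(F)(F)F
Why: O-Triflation of a primary alcohol at low temperature leaves the epoxide and its stereocentre untouched (the descriptor changes from S to R only through the priority rules).

Step 3
Reactants: 3 (5S)-3-acetyl-5-methyloxolan-2-one; 5 [(2R)-oxiran-2-yl]methyl trifluoromethanesulfonate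
Product: 8 (3E,5S)-3-[(5R)-5-(hydroxymethyl)oxolan-2-ylidene]-5-methyloxolan-2-one, via dilithium dienolate 6 (not isolated), via epoxy enolate 7 (not isolated)
Conditions: LiN(iPr)2 (2.1 equiv per 3), THF, 0 °C; 5 (1.05 equiv), −78 °C; LiClO4 (2 equiv), −78 → 20 °C; aq. NH4Cl
Reagents that add atoms: none
Why: The acetyl carbon of dianion 6 displaces the triflate of 5 at −78 °C (this forms the C3–C4 bond of ring A), and on warming with LiClO4 the enolate oxygen of 7 opens the epoxide at its inner carbon (this forms the O1–C2 bond). The closest known reaction type is the one-pot C,O-cyclodialkylation of dilithiated 1,3-dicarbonyl compounds with epibromohydrin or 1-bromo-2-chloroethane to 2-alkylidenetetrahydrofurans; here the release of epoxide strain drives the C–O bond formation. Ring A closes by a 5-exo-tet attack of oxygen on the epoxide. C2 of ring A is set by SN2 inversion at the epoxide carbon, whose configuration comes from (S)-glycidol, so the transfer should be stereospecific; C7 is carried from 3. The step needs C-alkylation at the triflate before the epoxide is touched (secured by the far better leaving group at −78 °C), closure through oxygen and not through the α-carbon (that carbon is fully substituted and a five-membered ring through it would be a disfavoured 5-(enolendo)-exo-tet closure), and 5-exo instead of 6-endo opening (the normal preference, helped by lithium coordination). The geometry of the new tetrasubstituted alkene is of no consequence because this double bond is protonated in step 9.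

Step 4
Reactants: 8 (3E,5S)-3-[(5R)-5-(hydroxymethyl)oxolan-2-ylidene]-5-methyloxolan-2-one
Product: 10 (3E,5S)-5-methyl-3-[(5S)-5-(pent-4-en-1-yl)oxolan-2-ylidene]oxolan-2-one, via primary triflate 9 (not isolated)
Conditions: Tf2O, 2,6-lutidine, CH2Cl2, −78 °C; quick ice-cold aq. NaHCO3 wash, dried cold, diluted with Et2O; then CH2=CHCH2CH2MgBr (1.5 equiv), CuBr·SMe2 (10 mol %), Et2O/THF, −50 → −20 °C
Reagents that add atoms: but-3-en-1-ylmagnesium bromide, C=CCC[Mg]Br
Why: Copper-catalysed sp3–sp3 coupling of a primary triflate with a Grignard reagent takes place at the exocyclic CH2 (the ring stereocentre is untouched) and should be much faster at −50 °C than addition of the Grignard reagent to the electron-rich vinylogous carbonate carbonyl, the pyridinium salt of the triflation being washed out first so that it cannot quench the Grignard reagent.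

Step 5
Reactants: 11 2-bromo-3,5-dimethoxybenzaldehyde
Product: 12 (1S)-1-(2-bromo-3,5-dimethoxyphenyl)but-3-en-1-ol
Conditions: (−)-Ipc2B(allyl) (from (+)-α-pinene, 1.2 equiv), Et2O, −78 °C; then NaOH, H2O2, 0 °C → rt
Reagents that add atoms: (−)-B-allyldiisopinocampheylborane, C=CCB([C@@H]1C[C@@H]2C[C@H]([C@H]1C)C2(C)C)[C@@H]1C[C@@H]2C[C@H]([C@H]1C)C2(C)C
Why: Brown allylboration through a closed chair transition state; the (−)-reagent should add to the Si face of the aryl aldehyde and so give the (S)-carbinol under reagent control.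

Step 6
Reactants: 12 (1S)-1-(2-bromo-3,5-dimethoxyphenyl)but-3-en-1-ol
Product: 15 (3S)-5,7-dimethoxy-3-(prop-2-en-1-yl)-2-benzofuran-1(3H)-one, via dilithiated aryl alkoxide 13 (not isolated), via hydroxy acid 14 (not isolated)
Conditions: n-BuLi (2.2 equiv), THF, −78 °C; CO2, −78 → 0 °C; 2 M HCl, rt
Reagents that add atoms: carbon dioxide, O=C=O
Why: Deprotonation of the hydroxyl and bromine–lithium exchange give the ortho-lithiated alkoxide, which is carboxylated; acid then closes the γ-lactone (phthalide) without breaking the benzylic C–O bond, so the configuration is retained.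

Step 7
Reactants: 10 (3E,5S)-5-methyl-3-[(5S)-5-(pent-4-en-1-yl)oxolan-2-ylidene]oxolan-2-one; 15 (3S)-5,7-dimethoxy-3-(prop-2-en-1-yl)-2-benzofuran-1(3H)-one
Product: 16 (3E,5S)-3-[(5S)-5-{(4E)-6-[(1S)-4,6-dimethoxy-3-oxo-1,3-dihydro-2-benzofuran-1-yl]hex-4-en-1-yl}oxolan-2-ylidene]-5-methyloxolan-2-one
Conditions: RuCl2(=CHPh)(H2IMes)(PCy3) (second-generation Grubbs catalyst, 5 mol %), 15 in excess (3 equiv; unreacted 15 and its homodimer recovered and reused), CH2Cl2, 40 °C
Reagents that add atoms: none
Why: Olefin cross-metathesis of two unhindered terminal alkenes with release of ethene; the excess of 15 suppresses the homodimer of 10, the tetrasubstituted push–pull alkene is inert, and the E/Z mixture at the new alkene is removed in step 8.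

Step 8
Reactants: 16 (3E,5S)-3-[(5S)-5-{(4E)-6-[(1S)-4,6-dimethoxy-3-oxo-1,3-dihydro-2-benzofuran-1-yl]hex-4-en-1-yl}oxolan-2-ylidene]-5-methyloxolan-2-one
Product: 17 (3E,5S)-3-[(5S)-5-{6-[(1S)-4,6-dimethoxy-3-oxo-1,3-dihydro-2-benzofuran-1-yl]hexyl}oxolan-2-ylidene]-5-methyloxolan-2-one
Conditions: H2 (1–3 atm), RhCl(PPh3)3 (5 mol %), toluene/EtOH, rt
Reagents that add atoms: none
Why: Homogeneous catalytic hydrogenation with RhCl(PPh3)3 should reduce only the disubstituted alkene and leave the tetrasubstituted vinylogous carbonate alkene, the benzylic lactone C–O bond and all stereocentres untouched.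

Step 9
Reactants: 17 (3E,5S)-3-[(5S)-5-{6-[(1S)-4,6-dimethoxy-3-oxo-1,3-dihydro-2-benzofuran-1-yl]hexyl}oxolan-2-ylidene]-5-methyloxolan-2-one
Product: 19 (3S)-5,7-dimethoxy-3-{6-[(2S,5S,7S)-7-methyl-1,6-dioxaspiro[4.4]nonan-2-yl]hexyl}-2-benzofuran-1(3H)-one, via disodium dicarboxylate 18 (not isolated)
Conditions: NaOH (2 M aq.), MeOH, 60 °C; then HCl to pH 1, THF/H2O, 45 °C; preparative HPLC separation from the spiro epimer, which is re-equilibrated (camphorsulfonic acid, CH2Cl2, rt) and recycled
Reagents that add atoms: none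
Why: Saponification opens the vinylogous carbonate lactone (and, reversibly, the phthalide), and on acidification C-protonation of the enol ether gives an oxocarbenium ion that loses CO2 like a β-keto acid, after which the freed C7 hydroxyl adds to the ring A oxocarbenium ion (acid-catalysed spiroketalization, ring B by 5-exo closure) and the phthalide relactonises; C2, C7 and the benzylic centre keep their C–O bonds, whereas spiro C5 is set under thermodynamic control with little expected bias, so the (5S) compound should have to be separated from its spiro epimer, which is funnelled back by re-equilibration.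

**Compound list**

1 | ethyl acetoacetate | CCOC(=O)CC(C)=O | starting material
2 | (S)-propylene oxide, (2S)-2-methyloxirane | C[C@H]1CO1 | starting material
3 | (5S)-3-acetyl-5-methyloxolan-2-one (C3 epimers and enol, all equivalent) | CC(=O)C1C[C@H](C)OC1=O | intermediate
4 | (S)-glycidol, [(2S)-oxiran-2-yl]methanol | OC[C@H]1CO1 | starting material
5 | [(2R)-oxiran-2-yl]methyl trifluoromethanesulfonate | FC(F)(F)S(=O)(=O)OC[C@H]1CO1 | intermediate
6 | dilithium dienolate of 3 | [Li+].[Li+].C=C([O-])C1=C([O-])O[C@@H](C)C1 | intermediate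
7 | lithium enolate of (5S)-5-methyl-3-{3-[(2S)-oxiran-2-yl]propanoyl}oxolan-2-one | [Li+].[O-]C(CC[C@H]1CO1)=C1C[C@H](C)OC1=O | intermediate
8 | (3E,5S)-3-[(5R)-5-(hydroxymethyl)oxolan-2-ylidene]-5-methyloxolan-2-one (E drawn; geometry inconsequential) | C[C@H]1C/C(C(=O)O1)=C2/CC[C@H](CO)O2 | intermediate
9 | [(2R,5E)-5-[(5S)-5-methyl-2-oxooxolan-3-ylidene]oxolan-2-yl]methyl trifluoromethanesulfonate | C[C@H]1C/C(C(=O)O1)=C2/CC[C@H](COS(=O)(=O)C(F)(F)F)O2 | intermediate
10 | (3E,5S)-5-methyl-3-[(5S)-5-(pent-4-en-1-yl)oxolan-2-ylidene]oxolan-2-one | C[C@H]1C/C(C(=O)O1)=C2/CC[C@H](CCCC=C)O2 | intermediate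
11 | 2-bromo-3,5-dimethoxybenzaldehyde | COc1cc(OC)c(Br)c(C=O)c1 | starting material
12 | (1S)-1-(2-bromo-3,5-dimethoxyphenyl)but-3-en-1-ol | COc1cc(OC)c(Br)c(c1)[C@@H](O)CC=C | intermediate
13 | lithium (1S)-1-(2-lithio-3,5-dimethoxyphenyl)but-3-en-1-olate | COc1cc(OC)c([Li])c(c1)[C@@H](O[Li])CC=C | intermediate
14 | 2-[(1S)-1-hydroxybut-3-en-1-yl]-4,6-dimethoxybenzoic acid | COc1cc(OC)c(C(=O)O)c(c1)[C@@H](O)CC=C | intermediate
15 | (3S)-5,7-dimethoxy-3-(prop-2-en-1-yl)-2-benzofuran-1(3H)-one | COc1cc(OC)c2c(c1)[C@H](CC=C)OC2=O | intermediate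
16 | (3E,5S)-3-[(5S)-5-{(4E)-6-[(1S)-4,6-dimethoxy-3-oxo-1,3-dihydro-2-benzofuran-1-yl]hex-4-en-1-yl}oxolan-2-ylidene]-5-methyloxolan-2-one (E/Z mixture at the chain alkene, E drawn) | C[C@H]1C/C(C(=O)O1)=C2/CC[C@H](CCC/C=C/C[C@@H]3OC(=O)c4c(OC)cc(OC)cc43)O2 | intermediate
17 | (3E,5S)-3-[(5S)-5-{6-[(1S)-4,6-dimethoxy-3-oxo-1,3-dihydro-2-benzofuran-1-yl]hexyl}oxolan-2-ylidene]-5-methyloxolan-2-one | C[C@H]1C/C(C(=O)O1)=C2/CC[C@H](CCCCCC[C@@H]3OC(=O)c4c(OC)cc(OC)cc43)O2 | intermediate
18 | disodium 2-[(1S)-7-{(2S,5E)-5-[(3S)-1-carboxylato-3-hydroxybutylidene]oxolan-2-yl}-1-hydroxyheptyl]-4,6-dimethoxybenzoate (both lactones of 17 opened) | [Na+].[Na+].C[C@H](O)C/C(C(=O)[O-])=C1/CC[C@H](CCCCCC[C@H](O)c2cc(OC)cc(OC)c2C(=O)[O-])O1 | intermediate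
19 | (3S)-5,7-dimethoxy-3-{6-[(2S,5S,7S)-7-methyl-1,6-dioxaspiro[4.4]nonan-2-yl]hexyl}-2-benzofuran-1(3H)-one | COc1cc(OC)c2c(c1)[C@H](CCCCCC[C@H]1CC[C@]3(CC[C@H](C)O3)O1)OC2=O | target

**Step count**

Total: 9 steps. Longest linear sequence: 6 steps (steps 2, 3, 4, 7, 8, 9 from (S)-glycidol; equally steps 1, 3, 4, 7, 8, 9 from ethyl acetoacetate).

**Steps most likely to fail, with fallbacks**

Step 3. After the C-alkylation the enolate may close through carbon onto the terminal epoxide carbon (a six-membered carbocycle) or may not close at all, and the base may consume the triflate before C-alkylation. The fallback replaces the glycidyl unit by a 1,2-cyclic sulfate that already carries the side chain, so that only one closure is possible. It sets out from 4: opening with but-3-en-1-ylmagnesium bromide (2.5 equiv) and CuI (THF, −30 °C) gives (2R)-hept-6-ene-1,2-diol F1. NaH and 1,1'-sulfonyldiimidazole (THF, −20 → 0 °C) convert F1 directly into the cyclic sulfate (4R)-4-(pent-4-en-1-yl)-1,3,2-dioxathiolane 2,2-dioxide F2, with no oxidant that could touch the terminal alkene. Dianion 6 (from 3) opens F2 at the primary carbon to the dilithium alkyl sulfate enolate F3. On warming, the enolate oxygen displaces the secondary sulfate with inversion; with this electrophile only the 5-exo closure through oxygen exists. This gives 10 directly, so the route is rejoined at 10 and step 4 is no longer needed.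

Step 4. Addition of the Grignard reagent to the vinylogous carbonate carbonyl, or its γ-deprotonation, may compete with the copper-mediated displacement, and the primary triflate may decompose before it couples. The fallback installs the chain first and forms ring A by cyclodehydration. It sets out from 3: (S)-epichlorohydrin and but-3-en-1-ylmagnesium bromide with CuI give (2S)-1-chlorohept-6-en-2-ol F4, which NaOH closes to (2S)-2-(pent-4-en-1-yl)oxirane F5. Dianion 6 (from 3) opens F5 at the terminal carbon (BF3·OEt2, THF, −78 °C) to (5S)-3-[(4S)-4-hydroxynon-8-enoyl]-5-methyloxolan-2-one F6. Its hydroxyl, with retained configuration, adds to the ketone and the hemiketal dehydrates with CF3CO2H in CH2Cl2 to 10. The route is rejoined at 10, and no organometallic reagent meets the lactone.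

Step 9. There is little thermodynamic discrimination at the spiro carbon, so poor selectivity there should force a separation on the final, most valuable compound. The fallback sets C5 before the fragments are joined. It sets out from 10: NaOH, then HCl, gives (2S,5S,7S)-7-methyl-2-(pent-4-en-1-yl)-1,6-dioxaspiro[4.4]nonane F7 together with its (2S,5R,7S) epimer F8. The pair is separated at this small, cheap stage and F8 is re-equilibrated with acid. F7 and 15 are joined by cross-metathesis with the same ruthenium catalyst to (3S)-5,7-dimethoxy-3-{(2E)-6-[(2S,5S,7S)-7-methyl-1,6-dioxaspiro[4.4]nonan-2-yl]hex-2-en-1-yl}-2-benzofuran-1(3H)-one F9. Hydrogenation with RhCl(PPh3)3 gives 19, where the route is rejoined; every operation after F7 is run without protic acid so that C5 is carried unchanged.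

**Further compounds**

F1 | step 3 | (2R)-hept-6-ene-1,2-diol | OC[C@H](O)CCCC=C
F2 | step 3 | (4R)-4-(pent-4-en-1-yl)-1,3,2-dioxathiolane 2,2-dioxide | C=CCCC[C@@H]1COS(=O)(=O)O1
F3 | step 3 | dilithium salt of the enolate of (5S)-5-methyl-3-[(4R)-4-(sulfonatooxy)non-8-enoyl]oxolan-2-one | [Li+].[Li+].[O-]S(=O)(=O)O[C@H](CCCC=C)CCC([O-])=C1C[C@H](C)OC1=O
F4 | step 4 | (2S)-1-chlorohept-6-en-2-ol | ClC[C@@H](O)CCCC=C
F5 | step 4 | (2S)-2-(pent-4-en-1-yl)oxirane | C=CCCC[C@H]1CO1
F6 | step 4 | (5S)-3-[(4S)-4-hydroxynon-8-enoyl]-5-methyloxolan-2-one | C=CCCC[C@H](O)CCC(=O)C1C[C@H](C)OC1=O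
F7 | step 9 | (2S,5S,7S)-7-methyl-2-(pent-4-en-1-yl)-1,6-dioxaspiro[4.4]nonane | C=CCCC[C@H]1CC[C@]2(CC[C@H](C)O2)O1
F8 | step 9 | (2S,5R,7S)-7-methyl-2-(pent-4-en-1-yl)-1,6-dioxaspiro[4.4]nonane | C=CCCC[C@H]1CC[C@@]2(CC[C@H](C)O2)O1
F9 | step 9 | (3S)-5,7-dimethoxy-3-{(2E)-6-[(2S,5S,7S)-7-methyl-1,6-dioxaspiro[4.4]nonan-2-yl]hex-2-en-1-yl}-2-benzofuran-1(3H)-one | COc1cc(OC)c2c(c1)[C@H](C/C=C/CCC[C@H]1CC[C@]3(CC[C@H](C)O3)O1)OC2=O
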